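**Strategy**

Everything rests on cutting the bond between the carbinol carbon Cα and its 3,4-dimethoxyphenyl ring (oxolane atoms: O1, C2H2, C3, C4-methyl, C5-aryl). On the oxolane the Cα side chain at C3 is cis to the C4 methyl, which an oxolane-3-carbaldehyde would lose by epimerization; in the ring-transposed γ-lactol, where O1 is bonded to Cα instead of C2, the same configuration is the all-trans, thermodynamically preferred one. The key step adds 3,4-dimethoxyphenylmagnesium bromide to this lactol (both anomers): the aryl–Cα bond forms and Cα is set in one operation, the alkoxide on C2 chelating magnesium to the unmasked aldehyde while C3 directs the attack. O1–C2 ring closure then completes the target.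

Key step: step 6

Remark (labels): in the lactone and lactol intermediates O1, C3, C4 and C5 keep the target labels; Cα is the ring carbonyl or hemiacetal carbon and C2 the exocyclic CH2O carbon.
Remark (step 1): it is assumed that (R)-TRIP gives (R)-carbinols from aryl aldehydes and allyl- or crotylboronic acid pinacol esters, hence the (S)-catalyst for the (1S,2S) product; if the sense is the opposite, the antipodal catalyst is used and nothing else changes.
Remark (step 6): 3,4-dimethoxyphenylmagnesium bromide is taken as the commercial 0.5 M THF solution.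

**Route**

Step 1
Reactants: 1 3,4-dimethoxybenzaldehyde; 2 (E)-crotylboronic acid pinacol ester
Product: 4 (1S,2S)-1-(3,4-dimethoxyphenyl)-2-methylbut-3-en-1-ol, via pinacol borate ester 3 (not isolated)
Conditions: (S)-TRIP [(S)-3,3'-bis(2,4,6-triisopropylphenyl)-1,1'-binaphthyl-2,2'-diyl hydrogen phosphate] (5 mol %), 4 Å MS, toluene, −30 °C; aq. NaHCO3 work-up
Reagents that add atoms: none
Why: Chiral phosphoric acid-catalysed crotylboration through a closed six-membered chair transition state, in which the E geometry of 2 translates into the anti C1/C2 relation and the (S)-catalyst is expected to select the aldehyde face that gives C1 S.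

Step 2
Reactants: 4 (1S,2S)-1-(3,4-dimethoxyphenyl)-2-methylbut-3-en-1-ol
Product: 6 (1S,2S)-1-(3,4-dimethoxyphenyl)-2-methylbutane-1,4-diol, via bis(9-BBN) adduct 5 (not isolated)
Conditions: 9-BBN (2.2 equiv), THF, 0 °C → rt; then NaOH, H2O2, 0 °C
Reagents that add atoms: hydrogen peroxide, OO
Why: Hydroboration–oxidation, in which boron adds to the terminal carbon of the monosubstituted alkene and oxidation gives the primary alcohol without touching either stereocenter.

Step 3
Reactants: 6 (1S,2S)-1-(3,4-dimethoxyphenyl)-2-methylbutane-1,4-diol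
Product: 8 (4S,5S)-5-(3,4-dimethoxyphenyl)-4-methyloxolan-2-one, via lactol 7 (not isolated)
Conditions: TEMPO (0.2 equiv), PhI(OAc)2 (2.5 equiv), CH2Cl2, rt
Reagents that add atoms: none
Why: TEMPO/oxoammonium oxidative lactonization, in which the primary alcohol is oxidized faster than the hindered secondary benzylic one, the aldehyde is trapped as lactol 7 and this is oxidized on to the trans lactone.

Step 4
Reactants: 8 (4S,5S)-5-(3,4-dimethoxyphenyl)-4-methyloxolan-2-one
Product: 10 (3R,4S,5S)-5-(3,4-dimethoxyphenyl)-3-(hydroxymethyl)-4-methyloxolan-2-one, via lithium enolate 9 (not isolated)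
Conditions: LDA (1.1 equiv), THF, −78 °C; CH2O (gas, from cracked paraformaldehyde), −78 → −40 °C; aq. NH4Cl
Reagents that add atoms: formaldehyde, C=O
Why: Aldol addition of a lactone lithium enolate to monomeric formaldehyde, in which the electrophile approaches the enolate face anti to the neighbouring C4 methyl, so that C3 is set trans to it (3R), which is also the thermodynamic arrangement.

Step 5
Reactants: 10 (3R,4S,5S)-5-(3,4-dimethoxyphenyl)-3-(hydroxymethyl)-4-methyloxolan-2-one
Product: 11 (3R,4S,5S)-5-(3,4-dimethoxyphenyl)-3-(hydroxymethyl)-4-methyloxolan-2-ol (mixture of anomers)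
Conditions: DIBAL-H (2.5 equiv), CH2Cl2, −78 °C; Rochelle salt work-up
Reagents that add atoms: none
Why: Partial lactone reduction with DIBAL-H, in which the aluminium hemiacetal is stable at −78 °C and collapses to the lactol only on work-up, no stereocenter of the all-trans ring being affected.

Step 6
Reactants: 11 (3R,4S,5S)-5-(3,4-dimethoxyphenyl)-3-(hydroxymethyl)-4-methyloxolan-2-ol; 12 3,4-dimethoxyphenylmagnesium bromide
Product: 14 (1R,2R,3S,4S)-1,4-bis(3,4-dimethoxyphenyl)-2-(hydroxymethyl)-3-methylbutane-1,4-diol, via open-chain hydroxy aldehyde 13 (not isolated)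
Conditions: 12 (4 equiv, 0.5 M in THF), THF, −40 → 0 °C; aq. NH4Cl
Reagents that add atoms: none
Why: The first two equivalents of 12 deprotonate both hydroxyls, the magnesium lactolate (either anomer) opens to aldehyde 13, and a further equivalent transfers the aryl group to the aldehyde carbon, forming the aryl–Cα bond. The closest known reaction type is the chelation-controlled addition of aryl Grignard reagents to γ-lactols used in furofuran and oxolane lignan synthesis. No ring is closed; the lactol ring is opened, which frees O1 from Cα for its final partner C2 in step 7. The new stereocenter Cα (R) is controlled by C3: the magnesium of the C2 alkoxide binds the aldehyde oxygen in a six-membered chelate and the aryl group enters anti to the C4 branch, and the Felkin–Anh conformer with that branch as the large group leads to the same face. The step needs facial selectivity at Cα and retention of the C3 configuration; the chelate is expected to secure the former, and the latter is safe because 11 is already the thermodynamic all-trans lactol and addition to the aldehyde should outrun enolization or retro-aldol loss of formaldehyde. The competing seven-membered chelate through the C5 alkoxide, which would deliver the epimer, is expected to be the weaker one.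

Step 7
Reactants: 14 (1R,2R,3S,4S)-1,4-bis(3,4-dimethoxyphenyl)-2-(hydroxymethyl)-3-methylbutane-1,4-diol
Product: 16 (R)-(3,4-dimethoxyphenyl)[(3R,4S,5S)-5-(3,4-dimethoxyphenyl)-4-methyloxolan-3-yl]methanol, via primary tosylate 15 (not isolated)
Conditions: TsCl (1.1 equiv), pyridine, 0 °C, then 50 °C
Reagents that add atoms: none
Why: Selective sulfonylation of the only primary hydroxyl followed by intramolecular Williamson etherification, in which the C5 hydroxyl closes the oxolane (5-exo-tet) much faster than the Cα hydroxyl could close an oxetane (4-exo-tet), and since substitution occurs at the CH2 carbon all four stereocenters are retained.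

**Compound list**

1 | 3,4-dimethoxybenzaldehyde (veratraldehyde) | COc1ccc(C=O)cc1OC | starting material
2 | (E)-crotylboronic acid pinacol ester, (E)-2-(but-2-en-1-yl)-4,4,5,5-tetramethyl-1,3,2-dioxaborolane | C/C=C/CB1OC(C)(C)C(C)(C)O1 | starting material
3 | pinacol borate ester of alcohol 4 (O–Bpin at C1) | COc1ccc([C@@H](OB2OC(C)(C)C(C)(C)O2)[C@@H](C)C=C)cc1OC | intermediate
4 | (1S,2S)-1-(3,4-dimethoxyphenyl)-2-methylbut-3-en-1-ol | COc1ccc([C@@H](O)[C@@H](C)C=C)cc1OC | intermediate
5 | bis(9-BBN) adduct of 4 (O-borinate at C1, B-alkyl at C4) | COc1ccc([C@@H](OB2C3CCCC2CCC3)[C@@H](C)CCB2C3CCCC2CCC3)cc1OC | intermediate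
6 | (1S,2S)-1-(3,4-dimethoxyphenyl)-2-methylbutane-1,4-diol | COc1ccc([C@@H](O)[C@@H](C)CCO)cc1OC | intermediate
7 | (4S,5S)-5-(3,4-dimethoxyphenyl)-4-methyloxolan-2-ol (anomers) | COc1ccc([C@H]2OC(O)C[C@@H]2C)cc1OC | intermediate
8 | (4S,5S)-5-(3,4-dimethoxyphenyl)-4-methyloxolan-2-one | COc1ccc([C@H]2OC(=O)C[C@@H]2C)cc1OC | intermediate
9 | lithium enolate of lactone 8 | COc1ccc([C@H]2OC(O[Li])=C[C@@H]2C)cc1OC | intermediate
10 | (3R,4S,5S)-5-(3,4-dimethoxyphenyl)-3-(hydroxymethyl)-4-methyloxolan-2-one (all-trans) | COc1ccc([C@H]2OC(=O)[C@@H](CO)[C@@H]2C)cc1OC | intermediate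
11 | (3R,4S,5S)-5-(3,4-dimethoxyphenyl)-3-(hydroxymethyl)-4-methyloxolan-2-ol (anomers) | COc1ccc([C@H]2OC(O)[C@@H](CO)[C@@H]2C)cc1OC | intermediate
12 | 3,4-dimethoxyphenylmagnesium bromide | COc1ccc([Mg]Br)cc1OC | starting material
13 | (2R,3S,4S)-4-(3,4-dimethoxyphenyl)-4-hydroxy-2-(hydroxymethyl)-3-methylbutanal (reacts as its bis(bromomagnesium) alkoxide) | COc1ccc([C@@H](O)[C@@H](C)[C@H](CO)C=O)cc1OC | intermediate
14 | (1R,2R,3S,4S)-1,4-bis(3,4-dimethoxyphenyl)-2-(hydroxymethyl)-3-methylbutane-1,4-diol | COc1ccc([C@@H](O)[C@@H](C)[C@H](CO)[C@@H](O)c2ccc(OC)c(OC)c2)cc1OC | intermediate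
15 | 4-methylbenzenesulfonate of triol 14 at the primary hydroxyl (configuration as in 14) | COc1ccc([C@@H](O)[C@@H](C)[C@H](COS(=O)(=O)c2ccc(C)cc2)[C@@H](O)c2ccc(OC)c(OC)c2)cc1OC | intermediate
16 | (R)-(3,4-dimethoxyphenyl)[(3R,4S,5S)-5-(3,4-dimethoxyphenyl)-4-methyloxolan-3-yl]methanol | COc1ccc([C@H]2OC[C@H]([C@@H](O)c3ccc(OC)c(OC)c3)[C@@H]2C)cc1OC | target

**Count and risks**

Total step count: 7. Longest linear sequence: 7 steps (1 → 16).

Steps most likely to fail:

1. Step 6 (key step). The aryl transfer may show poor facial selectivity, because the seven-membered chelate through the C5 alkoxide leads to the Cα epimer and competes with the six-membered one; enolization of the open aldehyde is a second risk. The fallback sets out from 11 and returns at 16. The addition is run as described and the unseparated mixture of 14 and its Cα epimer, the (1S)-triol F1, is taken through the conditions of step 7. This should give 16 together with its carbinol epimer F3 by way of the primary tosylate F2. Buffered Dess–Martin oxidation (NaHCO3, CH2Cl2, 0 °C) then merges 16 and F3 into the aryl ketone F4. A reagent-controlled Corey–Bakshi–Shibata reduction (Me-CBS oxazaborolidine of the enantiomeric series that gives the R carbinol, catecholborane, toluene, −78 °C; aryl as the large group) returns 16. Both added operations are non-basic, so the epimerizable C3 next to the ketone is not put at risk.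

2. Step 7. The sulfonylation may lose chemoselectivity: activation or ionization of one of the two electron-rich benzylic hydroxyls would lead to chloride, elimination or a 2,5-diaryl oxolane, and closure may be sluggish. The fallback sets out from 10 and returns at 16; the leaving group is installed before the second benzylic carbinol exists. TsCl in pyridine at 0 °C should give the tosyloxymethyl lactone F5, and DIBAL-H (1.2 equiv, CH2Cl2, −78 °C) the lactol tosylate F6. Treatment of F6 with 12 (3 equiv, THF, −40 → 0 °C), then t-BuOK, is expected to add the aryl group and close the oxolane in the same flask through the alkoxide of 15, giving 16 without a separate cyclization. Facial control at Cα then rests on the Felkin–Anh preference alone.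

3. Step 4. Conversion may be low through repolymerization of formaldehyde, a second hydroxymethylation, or retro-aldol reaction or dehydration of the β-hydroxy lactone during work-up. The fallback sets out from 8 and returns at 10. The lithium enolate 9 is carboxylated with CO2 (THF, −78 °C) to the trans α-carboxy lactone F7. Its acid group alone is then reduced with BH3·SMe2 (THF, 0 °C), a reagent that leaves the lactone untouched; the malonate-type C3 should equilibrate to the trans acid before reduction.

**Further compounds**

F1 | step 6 | (1S,2R,3S,4S)-1,4-bis(3,4-dimethoxyphenyl)-2-(hydroxymethyl)-3-methylbutane-1,4-diol | COc1ccc([C@@H](O)[C@@H](C)[C@H](CO)[C@H](O)c2ccc(OC)c(OC)c2)cc1OC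
F2 | step 6 | 4-methylbenzenesulfonate of triol F1 at the primary hydroxyl | COc1ccc([C@@H](O)[C@@H](C)[C@H](COS(=O)(=O)c2ccc(C)cc2)[C@H](O)c2ccc(OC)c(OC)c2)cc1OC
F3 | step 6 | (S)-(3,4-dimethoxyphenyl)[(3R,4S,5S)-5-(3,4-dimethoxyphenyl)-4-methyloxolan-3-yl]methanol | COc1ccc([C@H]2OC[C@H]([C@H](O)c3ccc(OC)c(OC)c3)[C@@H]2C)cc1OC
F4 | step 6 | (3,4-dimethoxyphenyl)[(3R,4S,5S)-5-(3,4-dimethoxyphenyl)-4-methyloxolan-3-yl]methanone | COc1ccc([C@H]2OC[C@H](C(=O)c3ccc(OC)c(OC)c3)[C@@H]2C)cc1OC
F5 | step 7 | [(3R,4S,5S)-5-(3,4-dimethoxyphenyl)-4-methyl-2-oxooxolan-3-yl]methyl 4-methylbenzenesulfonate | COc1ccc([C@H]2OC(=O)[C@@H](COS(=O)(=O)c3ccc(C)cc3)[C@@H]2C)cc1OC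
F6 | step 7 | [(3R,4S,5S)-5-(3,4-dimethoxyphenyl)-2-hydroxy-4-methyloxolan-3-yl]methyl 4-methylbenzenesulfonate (anomers) | COc1ccc([C@H]2OC(O)[C@@H](COS(=O)(=O)c3ccc(C)cc3)[C@@H]2C)cc1OC
F7 | step 4 | (3R,4S,5S)-5-(3,4-dimethoxyphenyl)-4-methyl-2-oxooxolane-3-carboxylic acid | COc1ccc([C@H]2OC(=O)[C@@H](C(=O)O)[C@@H]2C)cc1OC
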